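## Retrosynthetic overview

1. The target is (2S)-2′-geranyl-3′,4′,7-trihydroxyflavanone. The strategy rests on C2 of ring C, a benzylic carbon bonded to O1 and β to the C4 carbonyl. The C2–C1′ bond and the only stereocentre can therefore be made together by adding the ring-B aryl group to the C2=C3 bond of a chromone.
2. Last disconnection: the three O–MOM bonds (7-, 3′- and 4′-OH). Before it: C2–C1′, by rhodium/chiral-diene 1,4-arylation of 7-MOM-chromone with an ortho-geranyl arylboronic acid.
3. Boronic acid: C–B from C–Br (lithium exchange, borate). The aryl–CH2 (geranyl) bond comes from deprotonation of bis-MOM 4-bromocatechol between Br and OMOM, copper transmetalation and geranyl bromide.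
4. Ring order: no ring is built. Rings A and C arrive as 7-hydroxychromone, ring B as 4-bromocatechol.

Key step: step 5

Assumption: the (S,S)-antipode of the diene ligand is assigned to the (S)-flavanone by carrying over the facial preference this ligand family shows with cyclic enones; the sense would be checked on the first run and the antipodal ligand used if it proved opposite. Geranyl bromide is taken as the geometrically pure (E)-isomer.

## Route

Step 1
Reactants: 1 7-hydroxy-4H-chromen-4-one
Product: 2 7-(methoxymethoxy)-4H-chromen-4-one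
Conditions: MOMCl (1.3 equiv), K2CO3 (2 equiv), acetone, 0 °C → rt
Reagents that add atoms: chloromethyl methyl ether, COCCl
Why: Williamson-type O-alkylation, in which carbonate deprotonates the acidic 7-OH (a vinylogous acid through the pyranone carbonyl) and the phenoxide displaces chloride from the α-chloro ether, while the non-nucleophilic base should leave the pyranone ring closed.

Step 2
Reactants: 3 4-bromobenzene-1,2-diol
Product: 4 4-bromo-1,2-bis(methoxymethoxy)benzene
Conditions: NaH (2.4 equiv), THF/DMF, 0 °C; MOMCl (2.4 equiv), 0 °C → rt, under N2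
Reagents that add atoms: chloromethyl methyl ether, COCCl
Why: Double Williamson-type O-alkylation of the catechol dianion with the reactive α-chloro ether; the aryl bromide is inert, and MOM is chosen because it later acidifies and coordinates in the ring metalation and withstands the basic key step.

Step 3
Reactants: 4 4-bromo-1,2-bis(methoxymethoxy)benzene; 5 geranyl bromide [(2E)-1-bromo-3,7-dimethylocta-2,6-diene]
Product: 8 1-bromo-2-[(2E)-3,7-dimethylocta-2,6-dien-1-yl]-3,4-bis(methoxymethoxy)benzene, via aryllithium 6 (not isolated), via arylcopper 7 (not isolated)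
Conditions: lithium 2,2,6,6-tetramethylpiperidide (LiTMP, 1.2 equiv, from the amine and n-BuLi), THF, −78 °C; CuBr·SMe2 (1.2 equiv), −78 → −40 °C; 5 (1.3 equiv), −40 → 0 °C
Reagents that add atoms: none
Why: Directed ortho-metalation, in which the hindered amide base removes the most acidic ring proton (C3, flanked by the electron-withdrawing bromine and the lithium-coordinating OMOM group) without attacking the C–Br bond; this aryllithium is already the most stabilised regioisomer, so bromine migration has no driving force, and cold transmetalation to the arylcopper prevents loss of LiBr and lets the primary allylic bromide be substituted at its unhindered CH2 terminus with the (E)-alkene retained.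

Step 4
Reactants: 8 1-bromo-2-[(2E)-3,7-dimethylocta-2,6-dien-1-yl]-3,4-bis(methoxymethoxy)benzene
Product: 11 {2-[(2E)-3,7-dimethylocta-2,6-dien-1-yl]-3,4-bis(methoxymethoxy)phenyl}boronic acid, via aryllithium 9 (not isolated), via lithium aryltriisopropoxyborate 10 (not isolated)
Conditions: B(OiPr)3 (1.5 equiv), toluene/THF (4:1), −78 °C; n-BuLi (1.15 equiv) added slowly; → −20 °C; 1 M aq HCl to pH 5–6, 0 °C
Reagents that add atoms: triisopropyl borate, CC(C)OB(OC(C)C)OC(C)C; water, O
Why: Bromine–lithium exchange with in situ trapping, in which exchange at C–Br is faster at −78 °C than addition of n-BuLi to the borate, so the aryllithium is captured as the borate complex before it can abstract a benzylic–allylic proton or be butylated, and brief cold dilute acid hydrolyses the borate without touching the MOM acetals.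

Step 5
Reactants: 2 7-(methoxymethoxy)-4H-chromen-4-one; 11 {2-[(2E)-3,7-dimethylocta-2,6-dien-1-yl]-3,4-bis(methoxymethoxy)phenyl}boronic acid
Product: 12 (2S)-2-{2-[(2E)-3,7-dimethylocta-2,6-dien-1-yl]-3,4-bis(methoxymethoxy)phenyl}-7-(methoxymethoxy)-2,3-dihydro-4H-chromen-4-one
Conditions: [RhCl(C2H4)2]2 (2.5 mol %), (1S,4S)-2,5-diphenylbicyclo[2.2.2]octa-2,5-diene [(S,S)-Ph-bod*, 5.5 mol %], KOH (0.3 equiv, aq), 1,4-dioxane/H2O (10:1), 30 °C; 11 (1.6 equiv) added in two portions
Reagents that add atoms: none
Why: Hayashi–Miyaura reaction: hydroxide turns the chloride dimer into a diene-ligated Rh–OH species (monovalent rhodium throughout), which takes the aryl group from boron; the aryl–rhodium adds across the chromone C2=C3 bond by syn carbometalation to an oxa-π-allyl rhodium enolate, which water protonates at C3 with return of Rh–OH. The closest known reaction type is the rhodium/chiral-diene-catalysed asymmetric 1,4-addition of arylboronic acids to chromones, which gives flavanones directly. No ring is closed; one skeletal bond (C2–C1′) is formed on the intact chromone. The single stereocentre C2 is set by the catalyst alone, since the chromone is planar and achiral: the C2-symmetric diene holds the enone so that one phenyl group shields one enantioface of C2=C3, and the (S,S)-ligand is assigned to the (S)-product by the model stated above. The step needs 1,4- over 1,2-addition, and enone insertion over alkene insertion and over hydrolysis of the aryl–rhodium bond (net protodeboronation): the electron-poor, unhindered C2=C3 bond binds rhodium far better than the trisubstituted geranyl alkenes, the π-accepting diene speeds insertion, and portionwise addition of the boronic acid limits its decomposition. Sub-stoichiometric KOH, buffered by the excess boronic acid, keeps the medium near neutral so that the product should not open by retro-oxa-Michael (E1cB) reaction, which would erode the configuration at C2.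

Step 6
Reactants: 12 (2S)-2-{2-[(2E)-3,7-dimethylocta-2,6-dien-1-yl]-3,4-bis(methoxymethoxy)phenyl}-7-(methoxymethoxy)-2,3-dihydro-4H-chromen-4-one
Product: 13 (2S)-2-{2-[(2E)-3,7-dimethylocta-2,6-dien-1-yl]-3,4-dihydroxyphenyl}-7-hydroxy-2,3-dihydro-4H-chromen-4-one
Conditions: HCl (1.25 M in MeOH), THF co-solvent, rt → 40 °C, stopped at complete MOM removal
Reagents that add atoms: none
Why: Acid-catalysed acetal exchange (transacetalisation to dimethoxymethane in methanol), in which the three aryl MOM acetals ionise through oxocarbenium ions much faster than the trisubstituted alkenes are protonated in dilute methanolic HCl at or below 40 °C, and C2 is untouched because the flavanone ring does not open under mild acid.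

## Compound list

1 | 7-hydroxy-4H-chromen-4-one | O=c1ccoc2cc(O)ccc12 | starting material
2 | 7-(methoxymethoxy)-4H-chromen-4-one | O=c1ccoc2cc(OCOC)ccc12 | intermediate
3 | 4-bromobenzene-1,2-diol | Oc1ccc(Br)cc1O | starting material
4 | 4-bromo-1,2-bis(methoxymethoxy)benzene | COCOc1ccc(Br)cc1OCOC | intermediate
5 | geranyl bromide, (2E)-1-bromo-3,7-dimethylocta-2,6-diene | CC(C)=CCC/C(C)=C/CBr | starting material
6 | [6-bromo-2,3-bis(methoxymethoxy)phenyl]lithium (formed in the flask, step 3) | [Li]c1c(Br)ccc(OCOC)c1OCOC | intermediate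
7 | [6-bromo-2,3-bis(methoxymethoxy)phenyl]copper (formed in the flask, step 3) | [Cu]c1c(Br)ccc(OCOC)c1OCOC | intermediate
8 | 1-bromo-2-[(2E)-3,7-dimethylocta-2,6-dien-1-yl]-3,4-bis(methoxymethoxy)benzene | CC(C)=CCC/C(C)=C/Cc1c(Br)ccc(OCOC)c1OCOC | intermediate
9 | {2-[(2E)-3,7-dimethylocta-2,6-dien-1-yl]-3,4-bis(methoxymethoxy)phenyl}lithium (formed in the flask, step 4) | CC(C)=CCC/C(C)=C/Cc1c([Li])ccc(OCOC)c1OCOC | intermediate
10 | lithium {2-[(2E)-3,7-dimethylocta-2,6-dien-1-yl]-3,4-bis(methoxymethoxy)phenyl}tri(propan-2-yloxy)borate (formed in the flask, step 4) | CC(C)=CCC/C(C)=C/Cc1c([B-](OC(C)C)(OC(C)C)OC(C)C)ccc(OCOC)c1OCOC.[Li+] | intermediate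
11 | {2-[(2E)-3,7-dimethylocta-2,6-dien-1-yl]-3,4-bis(methoxymethoxy)phenyl}boronic acid | CC(C)=CCC/C(C)=C/Cc1c(B(O)O)ccc(OCOC)c1OCOC | intermediate
12 | (2S)-2-{2-[(2E)-3,7-dimethylocta-2,6-dien-1-yl]-3,4-bis(methoxymethoxy)phenyl}-7-(methoxymethoxy)-2,3-dihydro-4H-chromen-4-one | CC(C)=CCC/C(C)=C/Cc1c([C@@H]2CC(=O)c3ccc(OCOC)cc3O2)ccc(OCOC)c1OCOC | intermediate
13 | (2S)-2-{2-[(2E)-3,7-dimethylocta-2,6-dien-1-yl]-3,4-dihydroxyphenyl}-7-hydroxy-2,3-dihydro-4H-chromen-4-one | CC(C)=CCC/C(C)=C/Cc1c([C@@H]2CC(=O)c3ccc(O)cc3O2)ccc(O)c1O | target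

## Step count and risks

Total steps: 6. Longest linear sequence: 5 steps (3 → 4 → 8 → 11 → 12 → 13, steps 2 to 6); step 1 is the one-step side branch.

**Step 5.** Aryl transfer from boron is slowed by the ortho-geranyl group, so hydrolysis of the aryl–rhodium intermediate (net protodeboronation) may outpace insertion into the electron-rich 7-alkoxychromone. Facial discrimination may be insufficient, or hydroxide may open the product and erode the configuration at C2.

Fallback (closure of the C2–O1 bond in place of C2–C1′ coupling, with resolution); it sets out from 8 and returns at 12: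
- Bromine–lithium exchange on 8 (n-BuLi, THF, −78 °C, through 9) and a DMF quench should give 2-[(2E)-3,7-dimethylocta-2,6-dien-1-yl]-3,4-bis(methoxymethoxy)benzaldehyde F1.
- Commercial 2,4-dihydroxyacetophenone is protected at the non-chelated 4-OH (MOMCl, K2CO3, acetone) to give 1-[2-hydroxy-4-(methoxymethoxy)phenyl]ethan-1-one F2.
- Claisen–Schmidt condensation of F1 with F2 (KOH, EtOH, rt) should give (2E)-3-{2-[(2E)-3,7-dimethylocta-2,6-dien-1-yl]-3,4-bis(methoxymethoxy)phenyl}-1-[2-hydroxy-4-(methoxymethoxy)phenyl]prop-2-en-1-one F3.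
- Intramolecular oxa-Michael addition (NaOAc, EtOH, reflux) closes ring C to the racemic tris-MOM flavanone F4.
- Preparative chromatography on a polysaccharide-based chiral stationary phase then delivers the (S)-enantiomer, which is 12. The (R)-enantiomer is returned to the NaOAc conditions, where reversible ring opening racemises it for another pass.

**Step 3.** The ortho-bromo aryllithium 6 may lose LiBr (aryne formation) before it is transmetalated, and deprotonation or coupling at the position crowded by bromine may stay incomplete.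

Fallback (an O-carbamate in place of bromine as the flanking director and later boron handle); it sets out from 4 and returns at 12:
- Palladium-catalysed hydroxylation of 4 (Pd2(dba)3, t-BuXPhos, KOH, dioxane/H2O, 100 °C) should give 3,4-bis(methoxymethoxy)phenol F5.
- Et2NCOCl and K2CO3 in MeCN give 3,4-bis(methoxymethoxy)phenyl diethylcarbamate F6.
- s-BuLi/TMEDA in THF at −78 °C removes the proton flanked by the carbamate and the OMOM group (two cooperating directing groups, no halide to eliminate) to give [2-(diethylcarbamoyloxy)-5,6-bis(methoxymethoxy)phenyl]lithium F7.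
- CuBr·SMe2 converts it at −78 °C, before anionic ortho-Fries migration can set in, into [2-(diethylcarbamoyloxy)-5,6-bis(methoxymethoxy)phenyl]copper F8.
- Geranyl bromide 5 then gives 2-[(2E)-3,7-dimethylocta-2,6-dien-1-yl]-3,4-bis(methoxymethoxy)phenyl diethylcarbamate F9.
- KOH in refluxing aqueous EtOH cleaves the carbamate to 2-[(2E)-3,7-dimethylocta-2,6-dien-1-yl]-3,4-bis(methoxymethoxy)phenol F10.
- PhNTf2/Et3N in CH2Cl2 gives 2-[(2E)-3,7-dimethylocta-2,6-dien-1-yl]-3,4-bis(methoxymethoxy)phenyl trifluoromethanesulfonate F11.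
- Miyaura borylation (B2pin2, PdCl2(dppf), KOAc, dioxane, 80 °C) gives 2-{2-[(2E)-3,7-dimethylocta-2,6-dien-1-yl]-3,4-bis(methoxymethoxy)phenyl}-4,4,5,5-tetramethyl-1,3,2-dioxaborolane F12.
- F12 takes the place of 11 under the conditions of step 5 and so rejoins the route at 12.

**Step 6.** Protonation of the geranyl alkenes may compete with acetal cleavage, leading to addition of the 3′-OH to the neighbouring C2″=C3″ double bond (chroman formation) or to hydration of the diene.

Fallback (silyl transfer without Brønsted acid); it sets out from 12 and returns at 13: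
- TMSOTf and 2,2′-bipyridyl in MeCN at 0 °C should convert the three aryl MOM ethers into (2S)-2-{2-[(2E)-3,7-dimethylocta-2,6-dien-1-yl]-3,4-bis(trimethylsilyloxy)phenyl}-7-(trimethylsilyloxy)-2,3-dihydro-4H-chromen-4-one F13. The bipyridyl buffers the medium and carries off the methoxymethyl cation.
- Stirring with water at room temperature then hydrolyses the aryl silyl ethers to 13.

## Further compounds

F1 | step 5 | 2-[(2E)-3,7-dimethylocta-2,6-dien-1-yl]-3,4-bis(methoxymethoxy)benzaldehyde | CC(C)=CCC/C(C)=C/Cc1c(C=O)ccc(OCOC)c1OCOC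
F2 | step 5 | 1-[2-hydroxy-4-(methoxymethoxy)phenyl]ethan-1-one | CC(=O)c1ccc(OCOC)cc1O
F3 | step 5 | (2E)-3-{2-[(2E)-3,7-dimethylocta-2,6-dien-1-yl]-3,4-bis(methoxymethoxy)phenyl}-1-[2-hydroxy-4-(methoxymethoxy)phenyl]prop-2-en-1-one | CC(C)=CCC/C(C)=C/Cc1c(/C=C/C(=O)c2ccc(OCOC)cc2O)ccc(OCOC)c1OCOC
F4 | step 5 | racemic 2-{2-[(2E)-3,7-dimethylocta-2,6-dien-1-yl]-3,4-bis(methoxymethoxy)phenyl}-7-(methoxymethoxy)-2,3-dihydro-4H-chromen-4-one | CC(C)=CCC/C(C)=C/Cc1c(C2CC(=O)c3ccc(OCOC)cc3O2)ccc(OCOC)c1OCOC
F5 | step 3 | 3,4-bis(methoxymethoxy)phenol | COCOc1ccc(O)cc1OCOC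
F6 | step 3 | 3,4-bis(methoxymethoxy)phenyl diethylcarbamate | CCN(CC)C(=O)Oc1ccc(OCOC)c(OCOC)c1
F7 | step 3 | [2-(diethylcarbamoyloxy)-5,6-bis(methoxymethoxy)phenyl]lithium | CCN(CC)C(=O)Oc1ccc(OCOC)c(OCOC)c1[Li]
F8 | step 3 | [2-(diethylcarbamoyloxy)-5,6-bis(methoxymethoxy)phenyl]copper | CCN(CC)C(=O)Oc1ccc(OCOC)c(OCOC)c1[Cu]
F9 | step 3 | 2-[(2E)-3,7-dimethylocta-2,6-dien-1-yl]-3,4-bis(methoxymethoxy)phenyl diethylcarbamate | CC(C)=CCC/C(C)=C/Cc1c(OC(=O)N(CC)CC)ccc(OCOC)c1OCOC
F10 | step 3 | 2-[(2E)-3,7-dimethylocta-2,6-dien-1-yl]-3,4-bis(methoxymethoxy)phenol | CC(C)=CCC/C(C)=C/Cc1c(O)ccc(OCOC)c1OCOC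
F11 | step 3 | 2-[(2E)-3,7-dimethylocta-2,6-dien-1-yl]-3,4-bis(methoxymethoxy)phenyl trifluoromethanesulfonate | CC(C)=CCC/C(C)=C/Cc1c(OS(=O)(=O)C(F)(F)F)ccc(OCOC)c1OCOC
F12 | step 3 | 2-{2-[(2E)-3,7-dimethylocta-2,6-dien-1-yl]-3,4-bis(methoxymethoxy)phenyl}-4,4,5,5-tetramethyl-1,3,2-dioxaborolane | CC(C)=CCC/C(C)=C/Cc1c(B2OC(C)(C)C(C)(C)O2)ccc(OCOC)c1OCOC
F13 | step 6 | (2S)-2-{2-[(2E)-3,7-dimethylocta-2,6-dien-1-yl]-3,4-bis(trimethylsilyloxy)phenyl}-7-(trimethylsilyloxy)-2,3-dihydro-4H-chromen-4-one | CC(C)=CCC/C(C)=C/Cc1c([C@@H]2CC(=O)c3ccc(O[Si](C)(C)C)cc3O2)ccc(O[Si](C)(C)C)c1O[Si](C)(C)C
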